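**Strategy.** Each fisetinidol ring C (O1–C2–C3–C4, fused to resorcinol ring A and bearing the next arene at C4) is disconnected across O1–C2 and C3–C4. This gives an ortho-quinone methide (O1=C8a–C4a=C4) and an (E)-β-silylstyrene whose silicon is the masked 3-hydroxyl. One acid-catalysed, threefold inverse-demand hetero-Diels–Alder reaction then closes ring C of units T, M and U, forming six bonds and nine stereocentres. Its precursor is penta-O-benzylcatechin carrying one ortho-hydroxybenzhydrol at C8 and two linked ones at C6, with every other oxygen benzylated.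

Key step: step 13

**Remarks on the chemistry (assumptions).**
- Unit labels: B = catechin unit; U = fisetinidol unit on C8 of B; M = fisetinidol unit on C6 of B; T = terminal fisetinidol unit on C6 of M. Flavan numbering is used within each unit.
- The silicon substituents that are not transferred are treated as spectators. Benzyldimethylsilyl replaces phenyldimethylsilyl because a phenyl–silicon bond is cleaved only by electrophiles or hot strong base, which fourteen electron-rich benzyloxyarenes and the acid-labile ring C would not tolerate. A benzyl–silicon bond is cleaved by fluoride at 0 °C.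
- All three carbinol-forming metalation sites are fixed by halogens, because deprotonation of a resorcinol diether would occur between its two oxygens.
- The key step is written for whichever antipode of the acid opens the required methide face; the choice would be settled on a one-carbinol model.
- The carbinol centres are carried as epimer mixtures by design, since they become trigonal in the key step.
- 4-(Benzyloxy)-2-hydroxybenzaldehyde is taken as commercially available.
- Stoichiometry: step 9 builds two molecules of aldehyde 7 into its product, and step 13 builds in three molecules of silylstyrene 17, one per ring C; in step 13 each of these molecules is entered on its own.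

**Route**

Step 1
Reactants: 1 (+)-catechin
Product: 2 5,7,3',4'-tetra-O-benzylcatechin
Conditions: BnBr (4.4 equiv), K2CO3, DMF, 0 °C to rt
Reagents that add atoms: benzyl bromide, BrCc1ccccc1
Why: Williamson ether synthesis in which carbonate deprotonates only the four phenols, so the secondary C3 hydroxyl stays free and C2/C3 are untouched.

Step 2
Reactants: 2 5,7,3',4'-tetra-O-benzylcatechin
Product: 3 3,5,7,3',4'-penta-O-benzylcatechin
Conditions: NaH, BnBr, DMF, 0 °C to rt
Reagents that add atoms: benzyl bromide, BrCc1ccccc1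
Why: Williamson etherification of the C3 alkoxide; with no free phenol left, the base cannot open ring C through a quinone methide, so C2 should not epimerise.

Step 3
Reactants: 3 3,5,7,3',4'-penta-O-benzylcatechin
Product: 4 8-bromo-3,5,7,3',4'-penta-O-benzylcatechin
Conditions: NBS (1.0 equiv), CH2Cl2, −20 °C to rt
Reagents that add atoms: N-bromosuccinimide, O=C1CCC(=O)N1Br
Why: Electrophilic aromatic bromination of the phloroglucinol-type ring A, which in benzylated catechin reacts first at C8, while the catechol ring is far less nucleophilic.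

Step 4
Reactants: 4 8-bromo-3,5,7,3',4'-penta-O-benzylcatechin
Product: 5 8-bromo-6-iodo-3,5,7,3',4'-penta-O-benzylcatechin
Conditions: NIS (1.1 equiv), CF3CO2H (cat.), CH2Cl2/MeCN, 0 °C to rt
Reagents that add atoms: N-iodosuccinimide, O=C1CCC(=O)N1I
Why: Electrophilic aromatic iodination at C6, the only open position of ring A and flanked by two benzyloxy groups; two different halogens allow C6 to be metalated before C8.

Step 5
Reactants: 6 4-(benzyloxy)-2-hydroxybenzaldehyde
Product: 7 2-(allyloxy)-4-(benzyloxy)benzaldehyde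
Conditions: allyl bromide, K2CO3, DMF, rt
Reagents that add atoms: allyl bromide, C=CCBr
Why: Williamson etherification; allyl is chosen because it is later removed under non-acidic conditions that spare benzyl ethers and acid-labile benzhydrols.

Step 6
Reactants: 6 4-(benzyloxy)-2-hydroxybenzaldehyde
Product: 8 4-(benzyloxy)-5-bromo-2-hydroxybenzaldehyde
Conditions: NBS (1.0 equiv), MeCN, 0 °C to rt
Reagents that add atoms: N-bromosuccinimide, O=C1CCC(=O)N1Br
Why: Electrophilic aromatic bromination para to the free phenol and ortho to the benzyloxy group (C5), the less hindered of the two activated positions; this marks the future C6 of unit M.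

Step 7
Reactants: 8 4-(benzyloxy)-5-bromo-2-hydroxybenzaldehyde
Product: 9 2-(allyloxy)-4-(benzyloxy)-5-bromobenzaldehyde
Conditions: allyl bromide, K2CO3, DMF, rt
Reagents that add atoms: allyl bromide, C=CCBr
Why: Williamson etherification of the phenol, which leaves the aldehyde and the aryl bromide untouched.

Step 8
Reactants: 5 8-bromo-6-iodo-3,5,7,3',4'-penta-O-benzylcatechin; 9 2-(allyloxy)-4-(benzyloxy)-5-bromobenzaldehyde
Product: 11 [2-(allyloxy)-4-(benzyloxy)-5-bromophenyl](8-bromo-penta-O-benzylcatechin-6-yl)methanol (carbinol epimers), via C6 arylmagnesium chloride 10 (not isolated)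
Conditions: i-PrMgCl·LiCl (1.05 equiv), THF, −20 to 0 °C; then 9, −20 °C to rt; H2O
Reagents that add atoms: none
Why: Iodine–magnesium exchange is selective for the aryl iodide over both electron-rich aryl bromides, and the arylmagnesium then adds to the aldehyde (Grignard addition); the new carbinol centre is left uncontrolled.

Step 9
Reactants: 11 dibromo carbinol; 7 2-(allyloxy)-4-(benzyloxy)benzaldehyde (2.5 equiv)
Product: 13 tri-O-allyl tris(benzhydrol) (carbinol epimers), via trilithium species 12 (not isolated)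
Conditions: MeLi (1.0 equiv), THF, −78 °C; t-BuLi (4.2 equiv), −78 °C; then 7, −78 to 0 °C; H2O
Reagents that add atoms: none
Why: After deprotonation of the carbinol, twofold bromine–lithium exchange at −78 °C outruns any deprotonation of benzyl or allyl ethers, and both aryllithiums (C8 of unit B and C6 of unit M) undergo 1,2-addition to one molecule of aldehyde 7 each, installing the U and T carbinols in one operation.

Step 10
Reactants: 13 tri-O-allyl tris(benzhydrol)
Product: 14 tris(ortho-hydroxybenzhydrol) on penta-O-benzylcatechin (carbinol epimers)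
Conditions: Pd(PPh3)4 (10 mol%), morpholine, THF, rt
Reagents that add atoms: none
Why: Tsuji–Trost deallylation in which zerovalent palladium ionises the three aryl allyl ethers and morpholine traps the allyl groups; the medium stays basic, so benzyl ethers and the acid-labile benzhydrols should survive (isolation on Et3N-deactivated silica).

Step 11
Reactants: 15 3,4-bis(benzyloxy)benzaldehyde
Product: 16 1,2-bis(benzyloxy)-4-ethynylbenzene
Conditions: dimethyl (1-diazo-2-oxopropyl)phosphonate, K2CO3, MeOH/THF, rt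
Reagents that add atoms: dimethyl (1-diazo-2-oxopropyl)phosphonate, COP(=O)(OC)C(=[N+]=[N-])C(C)=O
Why: Seyferth–Gilbert homologation in its Ohira–Bestmann form: the diazomethylphosphonate anion formed by methanolysis converts the aldehyde into the terminal alkyne by addition–elimination, loss of N2 and 1,2-hydrogen shift.

Step 12
Reactants: 16 1,2-bis(benzyloxy)-4-ethynylbenzene
Product: 17 (E)-benzyl{2-[3,4-bis(benzyloxy)phenyl]ethenyl}dimethylsilane
Conditions: BnMe2SiH, Pt2[(CH2=CHSiMe2)2O]3 (1 mol%), P(t-Bu)3 (2 mol%), THF, 0 °C to rt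
Reagents that add atoms: benzyldimethylsilane, C[SiH](C)Cc1ccccc1
Why: Platinum-catalysed alkyne hydrosilylation (Chalk–Harrod mechanism): syn addition of Si–H with silicon at the terminal carbon, steered by the bulky phosphine, should give the (E)-β-silylstyrene.

Step 13
Reactants: 14 tris(ortho-hydroxybenzhydrol); 17 silylstyrene (4.5 equiv); 17 silylstyrene (second molecule built in); 17 silylstyrene (third molecule built in)
Product: 19 perbenzylated tris(3-silyl) tetramer, via tris(ortho-quinone methide) 18 (not isolated)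
Conditions: 3,3'-bis(2,4,6-triisopropylphenyl)-1,1'-binaphthyl-2,2'-diyl hydrogen phosphate (30 mol%, the enantiomer that gives the configurations drawn), 5 Å molecular sieves, toluene, −20 °C to rt; Et3N quench
Reagents that add atoms: second molecule of silylstyrene 17, C[Si](C)(Cc1ccccc1)/C=C/c1ccc(OCc2ccccc2)c(OCc2ccccc2)c1; third molecule of silylstyrene 17, C[Si](C)(Cc1ccccc1)/C=C/c1ccc(OCc2ccccc2)c(OCc2ccccc2)c1
Why: Proposed new method: the chiral phosphoric acid ionises each benzhydrol (both carbinol epimers converge, since C4 becomes trigonal) to an ortho-quinone methide O1=C8a–C4a=C4 that stays hydrogen-bonded to the phosphate, and one molecule of the electron-rich (E)-β-silylstyrene 17 per methide, three in all, adds across C4 and O1 in an inverse-demand hetero-Diels–Alder reaction with loss of three molecules of water overall; the closest known reaction type is the Brønsted-acid-catalysed [4+2] of ortho-quinone methides generated from ortho-hydroxybenzhydrols with styrenes, which has not been shown with a vinylsilane or three times in one molecule. Ring C of each of units T, M and U closes as a six-membered ring in a concerted but asynchronous [4+2] mode, C3–C4 forming ahead of O1–C2. Regiochemistry (silicon-bearing carbon to C4, aryl-bearing carbon to O1) follows from the positive charge that builds up on the alkene carbon benzylic to the 3,4-bis(benzyloxy)phenyl ring and β to silicon. In each ring C4 is set by the methide face left open by the phosphate, C2 by endo placement of the styrene aryl group under the E-methide (2,4-cis) and C3 by the E geometry of the alkene (2,3-trans and therefore 3,4-trans), so one facial choice fixes three centres. The step needs cycloaddition to win over loss of silicon from the β-silyl cation, over xanthene formation and over arene alkylation, which the precursor secures by placing the ring-oxygen nucleophile ortho to each methide, by benzyl caps on every other oxygen ortho to a carbinol and by an excess of 17. The carbinols that flank the phloroglucinol-type ring A of unit B should ionise first, so the phenol of unit M is built into its ring C before the T carbinol can use it to form a para-quinone methide, which would in any case revert.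

Step 14
Reactants: 19 perbenzylated tris(3-silyl) tetramer
Product: 21 tetradeca-O-benzyl tetramer with free 3-hydroxyls on units T, M and U, via tris(silanol) 20 (not isolated)
Conditions: Bu4NF, THF, 0 °C to rt; then KHCO3, H2O2 (30% aq), MeOH, rt to 40 °C
Reagents that add atoms: hydrogen peroxide, OO
Why: Tamao–Fleming oxidation: fluoride cleaves the benzyl–silicon bond to give a silanol, and hydroperoxide then induces 1,2-migration of C3 from silicon to oxygen with retention, so each hydroxyl takes the place of silicon without any electrophile or acid and the 3-O-benzyl group of unit B is untouched.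

Step 15
Reactants: 21 tetradeca-O-benzyl tetramer triol
Product: 22 fisetinidol-(4α→6)-fisetinidol-(4α→6)-[fisetinidol-(4α→8)]-catechin (target)
Conditions: H2 (1 atm), Pd(OH)2 on carbon, THF/MeOH/H2O, rt
Reagents that add atoms: none
Why: Hydrogenolysis of all fourteen benzyl ethers under neutral conditions, as is standard for benzylated flavan-3-ol oligomers; C2–O1 and C4–aryl bonds should not be cleaved and no stereocentre is touched.

**Compound list**

1 | (+)-catechin, (2R,3S)-2-(3,4-dihydroxyphenyl)chromane-3,5,7-triol | Oc1cc(O)c2c(c1)O[C@H](c1ccc(O)c(O)c1)[C@@H](O)C2 | starting material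
2 | 5,7,3',4'-tetra-O-benzylcatechin (2R,3S; 3-OH free) | C(c9ccccc9)Oc1cc(OCc9ccccc9)c2c(c1)O[C@H](c1ccc(OCc9ccccc9)c(OCc9ccccc9)c1)[C@@H](O)C2 | intermediate
3 | 3,5,7,3',4'-penta-O-benzylcatechin (2R,3S) | C(c9ccccc9)Oc1cc(OCc9ccccc9)c2c(c1)O[C@H](c1ccc(OCc9ccccc9)c(OCc9ccccc9)c1)[C@@H](OCc9ccccc9)C2 | intermediate
4 | 8-bromo-3,5,7,3',4'-penta-O-benzylcatechin (2R,3S) | C(c9ccccc9)Oc1cc(OCc9ccccc9)c2c(c1Br)O[C@H](c1ccc(OCc9ccccc9)c(OCc9ccccc9)c1)[C@@H](OCc9ccccc9)C2 | intermediate
5 | 8-bromo-6-iodo-3,5,7,3',4'-penta-O-benzylcatechin (2R,3S) | C(c9ccccc9)Oc1c(I)c(OCc9ccccc9)c2c(c1Br)O[C@H](c1ccc(OCc9ccccc9)c(OCc9ccccc9)c1)[C@@H](OCc9ccccc9)C2 | intermediate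
6 | 4-(benzyloxy)-2-hydroxybenzaldehyde | O=Cc1ccc(OCc2ccccc2)cc1O | starting material
7 | 2-(allyloxy)-4-(benzyloxy)benzaldehyde | O=Cc1ccc(OCc2ccccc2)cc1OCC=C | intermediate
8 | 4-(benzyloxy)-5-bromo-2-hydroxybenzaldehyde | O=Cc1cc(Br)c(OCc2ccccc2)cc1O | intermediate
9 | 2-(allyloxy)-4-(benzyloxy)-5-bromobenzaldehyde | O=Cc1cc(Br)c(OCc2ccccc2)cc1OCC=C | intermediate
10 | (8-bromo-3,5,7,3',4'-penta-O-benzylcatechin-6-yl)magnesium chloride (2R,3S) | C(c9ccccc9)Oc1c([Mg]Cl)c(OCc9ccccc9)c2c(c1Br)O[C@H](c1ccc(OCc9ccccc9)c(OCc9ccccc9)c1)[C@@H](OCc9ccccc9)C2 | intermediate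
11 | [2-(allyloxy)-4-(benzyloxy)-5-bromophenyl](8-bromo-3,5,7,3',4'-penta-O-benzylcatechin-6-yl)methanol; unit B (2R,3S), carbinol centre both epimers | C(c9ccccc9)Oc1c(C(O)c3cc(Br)c(OCc9ccccc9)cc3OCC=C)c(OCc9ccccc9)c2c(c1Br)O[C@H](c1ccc(OCc9ccccc9)c(OCc9ccccc9)c1)[C@@H](OCc9ccccc9)C2 | intermediate
12 | trilithium species: lithium alkoxide of 11 with C–Li in place of both C–Br bonds (C8 of unit B and C5 of the former bromophenyl ring) | C(c9ccccc9)Oc1c(C(O[Li])c3cc([Li])c(OCc9ccccc9)cc3OCC=C)c(OCc9ccccc9)c2c(c1[Li])O[C@H](c1ccc(OCc9ccccc9)c(OCc9ccccc9)c1)[C@@H](OCc9ccccc9)C2 | intermediate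
13 | tri-O-allyl tris(benzhydrol): penta-O-benzylcatechin (2R,3S) with CH(OH)[2-(allyloxy)-4-(benzyloxy)phenyl] at C8 and, at C6, CH(OH)Ar where Ar = 2-(allyloxy)-4-(benzyloxy)-5-{hydroxy[2-(allyloxy)-4-(benzyloxy)phenyl]methyl}phenyl; three carbinol centres as epimer mixtures | C(c9ccccc9)Oc1c(C(O)c3cc(C(O)c4ccc(OCc9ccccc9)cc4OCC=C)c(OCc9ccccc9)cc3OCC=C)c(OCc9ccccc9)c2c(c1C(O)c5ccc(OCc9ccccc9)cc5OCC=C)O[C@H](c1ccc(OCc9ccccc9)c(OCc9ccccc9)c1)[C@@H](OCc9ccccc9)C2 | intermediate
14 | key-step precursor: as 13 with the three allyloxy groups replaced by free phenols (each phenol ortho to one carbinol); unit B (2R,3S), carbinol centres unassigned | C(c9ccccc9)Oc1c(C(O)c3cc(C(O)c4ccc(OCc9ccccc9)cc4O)c(OCc9ccccc9)cc3O)c(OCc9ccccc9)c2c(c1C(O)c5ccc(OCc9ccccc9)cc5O)O[C@H](c1ccc(OCc9ccccc9)c(OCc9ccccc9)c1)[C@@H](OCc9ccccc9)C2 | intermediate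
15 | 3,4-bis(benzyloxy)benzaldehyde | O=Cc1ccc(OCc2ccccc2)c(OCc2ccccc2)c1 | starting material
16 | 1,2-bis(benzyloxy)-4-ethynylbenzene | C#Cc1ccc(OCc2ccccc2)c(OCc2ccccc2)c1 | intermediate
17 | (E)-benzyl{2-[3,4-bis(benzyloxy)phenyl]ethenyl}dimethylsilane | C[Si](C)(Cc1ccccc1)/C=C/c1ccc(OCc2ccccc2)c(OCc2ccccc2)c1 | intermediate
18 | tris(ortho-quinone methide) of 14, all three exocyclic C4a=C4 bonds E (formal fully dehydrated form; the methides are expected to arise and react one at a time) | C1=CC(OCc9ccccc9)=CC(=O)/C1=C/C3=CC(=C/c4c(OCc9ccccc9)c5c(c(/C=C6/C(=O)C=C(OCc9ccccc9)C=C6)c4OCc9ccccc9)O[C@H](c4ccc(OCc9ccccc9)c(OCc9ccccc9)c4)[C@@H](OCc9ccccc9)C5)\C(=O)C=C3OCc9ccccc9 | intermediate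
19 | key-step product: tetradeca-O-benzyl tetramer with SiMe2Bn on C3 of units T, M and U; each new ring C 2,4-cis-2,3-trans (C2 aryl and C4 aryl cis, C3 silicon trans to both), absolute configuration as in the SMILES; unit B (2R,3S) | c9ccccc9COc1ccc2c(c1)O[C@H](c1ccc(OCc9ccccc9)c(OCc9ccccc9)c1)[C@@H]([Si](C)(C)Cc9ccccc9)[C@@H]2c1cc2c(cc1OCc9ccccc9)O[C@H](c1ccc(OCc9ccccc9)c(OCc9ccccc9)c1)[C@@H]([Si](C)(C)Cc9ccccc9)[C@@H]2c1c(OCc9ccccc9)c2c(c([C@@H]3c4ccc(OCc9ccccc9)cc4O[C@H](c4ccc(OCc9ccccc9)c(OCc9ccccc9)c4)[C@H]3[Si](C)(C)Cc9ccccc9)c1OCc9ccccc9)O[C@H](c1ccc(OCc9ccccc9)c(OCc9ccccc9)c1)[C@@H](OCc9ccccc9)C2 | intermediate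
20 | tris(silanol): as 19 with SiMe2OH in place of each SiMe2Bn, same configuration | c9ccccc9COc1ccc2c(c1)O[C@H](c1ccc(OCc9ccccc9)c(OCc9ccccc9)c1)[C@@H]([Si](C)(C)O)[C@@H]2c1cc2c(cc1OCc9ccccc9)O[C@H](c1ccc(OCc9ccccc9)c(OCc9ccccc9)c1)[C@@H]([Si](C)(C)O)[C@@H]2c1c(OCc9ccccc9)c2c(c([C@@H]3c4ccc(OCc9ccccc9)cc4O[C@H](c4ccc(OCc9ccccc9)c(OCc9ccccc9)c4)[C@H]3[Si](C)(C)O)c1OCc9ccccc9)O[C@H](c1ccc(OCc9ccccc9)c(OCc9ccccc9)c1)[C@@H](OCc9ccccc9)C2 | intermediate
21 | tetradeca-O-benzyl tetramer with free 3-hydroxyls on units T, M and U (each 2,3-trans-3,4-trans) and the 3-O-benzyl group kept on unit B | c9ccccc9COc1ccc2c(c1)O[C@H](c1ccc(OCc9ccccc9)c(OCc9ccccc9)c1)[C@@H](O)[C@@H]2c1cc2c(cc1OCc9ccccc9)O[C@H](c1ccc(OCc9ccccc9)c(OCc9ccccc9)c1)[C@@H](O)[C@@H]2c1c(OCc9ccccc9)c2c(c([C@@H]3c4ccc(OCc9ccccc9)cc4O[C@H](c4ccc(OCc9ccccc9)c(OCc9ccccc9)c4)[C@H]3O)c1OCc9ccccc9)O[C@H](c1ccc(OCc9ccccc9)c(OCc9ccccc9)c1)[C@@H](OCc9ccccc9)C2 | intermediate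
22 | fisetinidol-(4α→6)-fisetinidol-(4α→6)-[fisetinidol-(4α→8)]-catechin; all four units 2R,3S, each interflavan bond trans to the adjacent 3-hydroxyl | Oc1ccc2c(c1)O[C@H](c1ccc(O)c(O)c1)[C@@H](O)[C@@H]2c1cc2c(cc1O)O[C@H](c1ccc(O)c(O)c1)[C@@H](O)[C@@H]2c1c(O)c2c(c([C@@H]3c4ccc(O)cc4O[C@H](c4ccc(O)c(O)c4)[C@H]3O)c1O)O[C@H](c1ccc(O)c(O)c1)[C@@H](O)C2 | target

**Totals.** 15 steps in all. Longest linear sequence: 10 steps (1 → 2 → 3 → 4 → 5 → 11 → 13 → 14 → 19 → 21 → 22, that is steps 1–4, 8–10, 13–15).

**Steps most likely to fail**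

1. Step 13 (proposed new method). After C3–C4 bond formation the β-silyl benzylic cation may lose silicon to the phosphate faster than O1 closes the ring, which would open the system to allylphenols and silylate the catalyst. Facial selectivity at one of the three methides may also be poor on a scaffold that already carries stereocentres. The fallback uses known chemistry, sets out from 14 and alkyne 16 and returns at 21, leaving silicon out altogether. Acid-catalysed annulation of the ortho-quinone methides with the aryl alkyne (FeCl3 or (R)-3,3'-bis(2,4,6-triisopropylphenyl)-1,1'-binaphthyl-2,2'-diyl hydrogen phosphate, toluene), a known route to 2-aryl-4H-chromenes, should give the tris(2-aryl-4H-chromene) F1, in which only C4 of units T, M and U is stereogenic. Hydroboration of the three enol-ether double bonds (BH3·SMe2, THF), known for flav-2-enes, places boron on C3 and hydrogen on C2 from the face opposite the C4 substituent and gives the tris(C3-borane) adduct F2. Oxidation in the same flask (NaBO3·4H2O) then gives the 2,3-trans-3,4-trans triol 21. Control of C4 is not assured here, so C4 diastereomers would have to be separated.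

2. Step 14. Fluoride may trigger anti-elimination across C3–Si and C2–O1, opening ring C to a phenoxide and an (E)-alkene, before the benzyl group leaves silicon. One of the three silicon groups may also remain unoxidised. The fallback sets out from 15 and returns at 21, and carries a strained siletane that takes up hydroperoxide under buffered aqueous conditions, so no anhydrous fluoride is needed. Takai iodo-olefination of 15 (CHI3, CrCl2, THF) should give (E)-1,2-bis(benzyloxy)-4-(2-iodoethenyl)benzene F3. Iodine–lithium exchange (t-BuLi, −78 °C) gives the (E)-alkenyllithium F4, which is trapped with 1-chloro-1-methylsiletane to give (E)-1-{2-[3,4-bis(benzyloxy)phenyl]ethenyl}-1-methylsiletane F5. Cycloaddition of three molecules of F5 with 14 under the conditions of step 13 gives the tris(1-methylsiletan-1-yl) tetramer F6. Its strained silicon opens and is oxidised directly (H2O2, KF, KHCO3, THF/MeOH, rt) and should give 21.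

3. Step 9. Double bromine–lithium exchange on an alkoxide-bearing substrate may stop halfway, or one aryllithium may be protonated inside a poorly soluble trilithium aggregate, leaving mono-adducts. The fallback sets out from 11 and returns at 13, and removes the charge from the substrate. Silylation of the carbinol (Et3SiCl, imidazole, DMF) gives the triethylsilyl ether F7, a neutral dibromide. Exchange with t-BuLi (4.2 equiv, THF, −78 °C) gives the dilithium species F8, which has no alkoxide and no silyl group within reach of either C–Li bond. Addition to 7 gives the mono-silylated tris(benzhydrol) F9, and Bu4NF (THF, 0 °C) frees the third carbinol to give 13.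

**Further compounds**

F1 | step 13 | tris(2-aryl-4H-chromene): as 21 but with a C2=C3 double bond and no C3 substituent in units T, M and U | c9ccccc9COc1ccc2c(c1)OC(c1ccc(OCc9ccccc9)c(OCc9ccccc9)c1)=C[C@@H]2c1cc2c(cc1OCc9ccccc9)OC(c1ccc(OCc9ccccc9)c(OCc9ccccc9)c1)=C[C@@H]2c1c(OCc9ccccc9)c2c(c([C@@H]3c4ccc(OCc9ccccc9)cc4OC(c4ccc(OCc9ccccc9)c(OCc9ccccc9)c4)=C3)c1OCc9ccccc9)O[C@H](c1ccc(OCc9ccccc9)c(OCc9ccccc9)c1)[C@@H](OCc9ccccc9)C2
F2 | step 13 | tris(C3-borane) adduct of F1, drawn with BH2 on C3 of units T, M and U | c9ccccc9COc1ccc2c(c1)O[C@H](c1ccc(OCc9ccccc9)c(OCc9ccccc9)c1)[C@@H](B)[C@@H]2c1cc2c(cc1OCc9ccccc9)O[C@H](c1ccc(OCc9ccccc9)c(OCc9ccccc9)c1)[C@@H](B)[C@@H]2c1c(OCc9ccccc9)c2c(c([C@@H]3c4ccc(OCc9ccccc9)cc4O[C@H](c4ccc(OCc9ccccc9)c(OCc9ccccc9)c4)[C@H]3B)c1OCc9ccccc9)O[C@H](c1ccc(OCc9ccccc9)c(OCc9ccccc9)c1)[C@@H](OCc9ccccc9)C2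
F3 | step 14 | (E)-1,2-bis(benzyloxy)-4-(2-iodoethenyl)benzene | I/C=C/c1ccc(OCc2ccccc2)c(OCc2ccccc2)c1
F4 | step 14 | (E)-{2-[3,4-bis(benzyloxy)phenyl]ethenyl}lithium | [Li]/C=C/c1ccc(OCc2ccccc2)c(OCc2ccccc2)c1
F5 | step 14 | (E)-1-{2-[3,4-bis(benzyloxy)phenyl]ethenyl}-1-methylsiletane | C[Si]1(CCC1)/C=C/c1ccc(OCc2ccccc2)c(OCc2ccccc2)c1
F6 | step 14 | tris(1-methylsiletan-1-yl) tetramer: as 19 with 1-methylsiletan-1-yl in place of each SiMe2Bn | c9ccccc9COc1ccc2c(c1)O[C@H](c1ccc(OCc9ccccc9)c(OCc9ccccc9)c1)[C@@H]([Si]8(C)CCC8)[C@@H]2c1cc2c(cc1OCc9ccccc9)O[C@H](c1ccc(OCc9ccccc9)c(OCc9ccccc9)c1)[C@@H]([Si]8(C)CCC8)[C@@H]2c1c(OCc9ccccc9)c2c(c([C@@H]3c4ccc(OCc9ccccc9)cc4O[C@H](c4ccc(OCc9ccccc9)c(OCc9ccccc9)c4)[C@H]3[Si]8(C)CCC8)c1OCc9ccccc9)O[C@H](c1ccc(OCc9ccccc9)c(OCc9ccccc9)c1)[C@@H](OCc9ccccc9)C2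
F7 | step 9 | triethylsilyl ether of 11 | C(c9ccccc9)Oc1c(C(O[Si](CC)(CC)CC)c3cc(Br)c(OCc9ccccc9)cc3OCC=C)c(OCc9ccccc9)c2c(c1Br)O[C@H](c1ccc(OCc9ccccc9)c(OCc9ccccc9)c1)[C@@H](OCc9ccccc9)C2
F8 | step 9 | dilithium species from F7 (C–Li in place of both C–Br bonds) | C(c9ccccc9)Oc1c(C(O[Si](CC)(CC)CC)c3cc([Li])c(OCc9ccccc9)cc3OCC=C)c(OCc9ccccc9)c2c(c1[Li])O[C@H](c1ccc(OCc9ccccc9)c(OCc9ccccc9)c1)[C@@H](OCc9ccccc9)C2
F9 | step 9 | 13 with the carbinol between units B and M as its triethylsilyl ether | C(c9ccccc9)Oc1c(C(O[Si](CC)(CC)CC)c3cc(C(O)c4ccc(OCc9ccccc9)cc4OCC=C)c(OCc9ccccc9)cc3OCC=C)c(OCc9ccccc9)c2c(c1C(O)c5ccc(OCc9ccccc9)cc5OCC=C)O[C@H](c1ccc(OCc9ccccc9)c(OCc9ccccc9)c1)[C@@H](OCc9ccccc9)C2
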